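## Analysis of the target

The target is a β-hydroxy dihydrochalcone. A three-carbon chain C(=O)–CH2–CH(OH) joins C5 of a 6-hydroxy-2,3-dihydrobenzofuran (benzene ring C fused to dihydrofuran ring D) to C6 of a 2,2-dimethylchroman (benzene ring A fused to pyran ring B). There are two stereocentres, both S: the benzylic carbinol carbon of the chain, and C2 of ring D, which carries a 2-hydroxypropan-2-yl group. They lie seven bonds apart, with ring C and the carbonyl between them, so neither can direct the other. Each must be set by its own catalyst, and the two diastereomers would be hard to separate.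

The aldol unit is the fragile part. The carbinol is benzylic and para to the chroman oxygen, so it ionises under acid. Under base the ketone enolises and expels hydroxide, or the chain fragments by retro-aldol. The ortho phenol on C6 would then close the resulting enone to a flavanone. The ortho-hydroxyaryl ketone is also open to Dakin-type oxidative cleavage, and the tertiary alcohol beside the C2–O1 bond invites ionisation and ring expansion under Lewis acids.

The strategy rests on one feature. The CH2 and CH(OH) carbons between the carbonyl carbon and C6 of ring A are a two-carbon unit with a heteroatom at its benzylic end. With boron in place of oxygen this unit is a vinylboronate, flanked by an acyl group on C5 of ring C and by an aryl group.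

## Retrosynthetic reasoning

**17 to 16.** The last operation frees the C6 phenol from its triisopropylsilyl ether 16. The silyl group is needed earlier: it keeps the phenol out of photocatalyst quenching and C–O coupling, and it blocks Dakin cleavage during the C–B oxidation. It leaves with buffered fluoride, which is neither acidic nor strongly basic.

**16 to 15.** The carbinol C–O bond is traced back to a C–B bond. The hydroxyl is the leaving group in every decomposition path of the aldol, so it is best introduced after the skeleton is complete. A pinacol boronate β to a ketone does not eliminate, and its oxidation proceeds with retention, so the configuration of 15 carries over to 16.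

**15 to 10, 12 and 13.** Two bonds are cut at once: carbonyl carbon to CH2, and benzylic carbon to C6 of ring A. The two carbons between them are the vinyl unit of 13; the acyl carbon comes from the keto acid 10 by loss of CO2, and the aryl group from the bromide 12. The classical cut at CH2–CH(OH) is avoided because an acetate-type aldol gives poor enantiocontrol and installs the sensitive hydroxyl during assembly. A cut at C5–C(=O) would put the aldol unit under Friedel–Crafts conditions. The forward reaction must add the acyl radical to the alkene before nickel captures it, and must set the benzylic configuration from the ligand alone.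

**12 to 11 and 2.** Ring B is cut at C4a–C4 and O1–C2. An acid-catalysed union of the phenol 11 with isoprene 2 forms both bonds. The para bromine blocks the para position and is the handle for the coupling.

**10 to 9, then to 6 and 7 via 8.** The acid comes from its ethyl ester 9. The C5–C(=O) bond is cut to an aryl nucleophile 8 and diethyl oxalate 7. A Lewis-acid Friedel–Crafts glyoxylation is avoided because the tertiary carbinol next to C2–O1 would ionise and could expand ring D or erode C2. An arylmagnesium is used in place of an aryllithium because an ortho-silyloxy aryllithium is prone to a 1,3 shift of silicon from oxygen to carbon.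

**6 to 5.** The C5–I bond is made by electrophilic iodination. C5 is para to O1 and ortho to the silyloxy group. C7 lies between both oxygens and is shielded by the silyl group, and C4 is not activated.

**5 to 4 to 3.** The tertiary alcohol comes from the isopropenyl group by radical Markovnikov hydration, which needs no acid and does not touch C2. The phenol is silylated first so that cobalt and oxygen do not oxidise it. The same silyl group serves to the end.

**3 to 1 and 2.** Ring D is cut at C3a–C3 and O1–C2. A palladium-catalysed heteroannulation of the ortho-bromophenol unit of 1 with isoprene 2 forms both bonds and sets C2 under ligand control.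

## Alternatives that were turned down

**Alternative 1:** chiral-pool route to ring D from L-tyrosine A1.
- **Disconnection:** the C7a–O1 bond of ring D. A1 supplies ring C, C3 and the C2 stereocentre through the diol (S)-1-[4-(benzyloxy)phenyl]-3-methylbutane-2,3-diol A2.
- **Key step:** the secondary hydroxyl of A2 binds divalent palladium and directs palladation of one of the two equivalent positions ortho to the benzylic CH2. Oxidation to tetravalent palladium by a hypervalent iodine oxidant triggers C–O reductive elimination to (S)-6-benzyloxy-2-(2-hydroxypropan-2-yl)-2,3-dihydrobenzofuran A3.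
- **For:** C2 is bought with certain configuration, and no regiochemical question arises in the C–H step.
- **Against:** it solves only ring D. The C5 acyl group, the chain and the carbinol centre remain open, so a second strategy is still needed. A secondary alcohol is a weak director under these oxidising conditions and is prone to oxidation to the ketone, and the neighbouring tertiary hydroxyl can compete toward a six-membered ether. A1 to A2 takes about four steps, and the benzyl ether must later be exchanged for a silyl ether, so the fragment costs about seven steps against three to reach 5.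
- **Comparison:** it is stronger on certainty of the C2 configuration. The chosen route offers a one-step catalytic ring D synthesis and a convergent answer for the chain.

**Alternative 2:** de novo construction of ring C.
- **Disconnection:** the C5–C6 and C3a–C4 bonds of ring C, between the diene (S)-5-[2,2-bis(trimethylsilyloxy)ethenyl]-2-[2-(triethylsilyloxy)propan-2-yl]-2,3-dihydrofuran A4 and the ynone (S)-5-(tert-butyldimethylsilyloxy)-5-(2,2-dimethylchroman-6-yl)pent-1-yn-3-one A5.
- **Key step:** the ketene acetal diene A4 adds to A5 with the polarity-dictated orientation, and loss of a silanol aromatises the adduct to the bis-silyl ether A6.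
- **For:** the substitution pattern of ring C is fixed by the polarisation of the partners, with no electrophilic substitution. The phenol emerges free, and the carbinol arrives protected, so no late C–B oxidation is needed. On these points it is stronger than the chosen route.
- **Against:** both stereocentres must be made beforehand in separate sequences. A4 is a hydrolytically labile ketene acetal on an enol ether and is long to prepare with its C2 centre. A5 is a β-silyloxy ynone that can eliminate or accept nucleophiles. A benzene ring that can be bought is built from scratch.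
- **Comparison:** the chosen route is shorter, uses robust intermediates and sets the carbinol in the coupling itself.

**Alternative 3:** late heteroannulation on the full skeleton.
- **Disconnection:** the C3a–C3 and O1–C2 bonds of ring D at the end, between the bromo ketone (S)-1-(5-bromo-2,4-dihydroxyphenyl)-3-(tert-butyldimethylsilyloxy)-3-(2,2-dimethylchroman-6-yl)propan-1-one A7 and isoprene 2.
- **Key step:** zerovalent palladium inserts into the C–Br bond of A7, isoprene is carbopalladated, and the 4-hydroxyl closes the allyl-palladium to the isopropenyl dihydrobenzofuran A8. Hydration and desilylation follow.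
- **For:** the reaction class is the one used in step 1. The ketone activates the C–Br bond and its hydrogen-bonded ortho hydroxyl stays out of competition, so A7 is electronically a better substrate than 1. No new method is needed anywhere, and the step count is comparable. On precedent it is as strong as or stronger than the chosen route.
- **Against:** base and heat act on a β-silyloxy ketone, which can eliminate to the enone and close to a flavanone. The carbinol must be set earlier by an asymmetric acetate-type aldol or ketone reduction, with its own phenol protection. Hydration then runs late on a free phenol. The sequence is linear and exposes the most valuable intermediate to palladium.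
- **Comparison:** the chosen route offers convergence and keeps the aldol unit out of all but the last two steps. Its two stereocentres are set in operations that never meet.

Key step: step 8

Assumption: the sense of induction of the chiral ligands in steps 1 and 8 cannot be derived from structure alone; in each case the ligand antipode that delivers the S centre is taken, both antipodes being accessible.

## Route

Step 1
Reactants: 1 4-bromoresorcinol (4-bromobenzene-1,3-diol); 2 isoprene (2-methylbuta-1,3-diene)
Product: 3 (S)-2-(prop-1-en-2-yl)-2,3-dihydro-1-benzofuran-6-ol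
Conditions: Pd2(dba)3 (2.5 mol%), chiral sulfinamide–monophosphine ligand (TY-Phos type, 10 mol%), NaOPh (2.5 equiv), 2 (4 equiv), CH2Cl2, 60 °C, sealed tube
Reagents that add atoms: none
Why: Asymmetric Larock-type heteroannulation (Heck/Tsuji–Trost): oxidative addition into C–Br, insertion of the unsubstituted vinyl terminus of isoprene, and 5-exo attack of the ortho phenoxide on the allyl-palladium should close ring D with the isopropenyl group on C2. The chiral ligand controls C2 in the C–O bond-forming step, and the para hydroxyl cannot cyclise.

Step 2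
Reactants: 3 (S)-2-(prop-1-en-2-yl)-2,3-dihydro-1-benzofuran-6-ol
Product: 4 triisopropyl{[(S)-2-(prop-1-en-2-yl)-2,3-dihydro-1-benzofuran-6-yl]oxy}silane
Conditions: TIPSCl (1.2 equiv), imidazole (2.5 equiv), DMF, rt
Reagents that add atoms: triisopropylsilyl chloride, CC(C)[Si](Cl)(C(C)C)C(C)C
Why: Standard silylation of the only hydroxyl; the bulky silyl ether should survive the later magnesium, hydroxide and perborate steps and shields C7.

Step 3
Reactants: 4 triisopropyl{[(S)-2-(prop-1-en-2-yl)-2,3-dihydro-1-benzofuran-6-yl]oxy}silane
Product: 5 2-{(S)-6-[(triisopropylsilyl)oxy]-2,3-dihydro-1-benzofuran-2-yl}propan-2-ol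
Conditions: Co(acac)2 (20 mol%), PhSiH3 (2.5 equiv), O2 (1 atm), THF, rt
Reagents that add atoms: dioxygen, O=O
Why: Mukaiyama hydration: hydrogen-atom transfer to the 1,1-disubstituted alkene gives the tertiary radical, which is trapped by oxygen and reduced to the Markovnikov alcohol. No acid is present and C2 is not touched.

Step 4
Reactants: 5 2-{(S)-6-[(triisopropylsilyl)oxy]-2,3-dihydro-1-benzofuran-2-yl}propan-2-ol
Product: 6 2-{(S)-5-iodo-6-[(triisopropylsilyl)oxy]-2,3-dihydro-1-benzofuran-2-yl}propan-2-ol
Conditions: NIS (1.05 equiv), MeCN, 0 °C to rt, dark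
Reagents that add atoms: N-iodosuccinimide, O=C1CCC(=O)N1I
Why: Electrophilic aromatic iodination should go to C5, which is para to O1 and ortho to the silyloxy group; C7 is flanked by both oxygens and shielded by the silyl group, and C4 is meta to both donors.

Step 5
Reactants: 6 2-{(S)-5-iodo-6-[(triisopropylsilyl)oxy]-2,3-dihydro-1-benzofuran-2-yl}propan-2-ol; 7 diethyl oxalate
Product: 9 ethyl 2-{(S)-2-(2-hydroxypropan-2-yl)-6-[(triisopropylsilyl)oxy]-2,3-dihydro-1-benzofuran-5-yl}-2-oxoacetate, via arylmagnesium chloride alkoxide 8 (not isolated)
Conditions: i-PrMgCl·LiCl (2.2 equiv), THF, −20 to 0 °C; then added to 7 (3 equiv), THF, −78 °C; aq. NH4Cl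
Reagents that add atoms: none
Why: The first equivalent deprotonates the tertiary alcohol and the second performs iodine–magnesium exchange. Inverse addition to excess oxalate at low temperature should stop at the keto ester, because the tetrahedral adduct persists until the quench. The arylmagnesium does not undergo the silyl shift that an aryllithium would.

Step 6
Reactants: 9 ethyl 2-{(S)-2-(2-hydroxypropan-2-yl)-6-[(triisopropylsilyl)oxy]-2,3-dihydro-1-benzofuran-5-yl}-2-oxoacetate
Product: 10 2-{(S)-2-(2-hydroxypropan-2-yl)-6-[(triisopropylsilyl)oxy]-2,3-dihydro-1-benzofuran-5-yl}-2-oxoacetic acid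
Conditions: LiOH·H2O (1.5 equiv), THF/H2O 4:1, 0 °C, short reaction time; then 1 M HCl to pH 3, 0 °C
Reagents that add atoms: lithium hydroxide, [Li+].[OH-]
Why: Saponification of an α-keto ester is fast at 0 °C because the neighbouring ketone activates the ester. The hindered aryl triisopropylsilyl ether should survive the brief exposure.

Step 7
Reactants: 11 4-bromophenol; 2 isoprene
Product: 12 6-bromo-2,2-dimethylchroman (6-bromo-2,2-dimethyl-3,4-dihydro-2H-1-benzopyran)
Conditions: Bi(OTf)3 (5 mol%), 2 (1.5 equiv, slow addition), toluene, 40 °C
Reagents that add atoms: none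
Why: Acid-catalysed chroman synthesis from a phenol and isoprene: Friedel–Crafts prenylation ortho to the hydroxyl (para is blocked by bromine), then Markovnikov hydroalkoxylation of the prenyl alkene closes ring B.

Step 8
Reactants: 10 2-{(S)-2-(2-hydroxypropan-2-yl)-6-[(triisopropylsilyl)oxy]-2,3-dihydro-1-benzofuran-5-yl}-2-oxoacetic acid; 12 6-bromo-2,2-dimethylchroman; 13 vinylboronic acid pinacol ester (2-ethenyl-4,4,5,5-tetramethyl-1,3,2-dioxaborolane)
Product: 15 (S)-3-(2,2-dimethylchroman-6-yl)-1-{(S)-2-(2-hydroxypropan-2-yl)-6-[(triisopropylsilyl)oxy]-2,3-dihydro-1-benzofuran-5-yl}-3-(4,4,5,5-tetramethyl-1,3,2-dioxaborolan-2-yl)propan-1-one, via potassium keto carboxylate 14 (not isolated)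
Conditions: 10 (1.0 equiv), 12 (1.5 equiv), 13 (4 equiv), Ir[dF(CF3)ppy]2(dtbbpy)PF6 (2 mol%), NiBr2(dme) (10 mol%), chiral 4,4'-disubstituted 2,2'-bi(4,5-dihydroimidazole) ligand (12 mol%), K2HPO4 (2 equiv), DMA/DME, blue LEDs (450 nm), 10 °C
Reagents that add atoms: none
Why: Proposed new method: the excited iridium photocatalyst oxidises carboxylate 14, and loss of CO2 leaves a nucleophilic aroyl radical that adds to the CH2 terminus of 13, because the new radical is stabilised by the vacant orbital on boron. That α-boryl radical is captured by the chiral aryl–nickel bromide formed by oxidative addition of zerovalent nickel into the C–Br bond of 12, and reductive elimination from the trivalent alkyl(aryl)nickel forms the bond to C6 of ring A. The reduced iridium complex then returns monovalent nickel to zerovalent nickel, so the cycle is redox-neutral. The closest known reaction types are nickel/photoredox three-component alkyl-arylations of vinylboronates, their ligand-controlled asymmetric versions, and decarboxylative acyl radical formation from α-keto acids for nickel-catalysed ketone synthesis; the combination of an aroyl radical with enantioselective capture is new. No ring is closed. The benzylic stereocentre arises from a planar radical, so only the chiral ligand on nickel fixes it during capture and reductive elimination; the C2 centre seven bonds away has no say. The step needs radical addition to 13 to outrun direct capture of the aroyl radical by nickel, which the excess of 13 and the modest nickel loading are meant to secure. The silyl ether keeps the phenol out of photocatalyst quenching and C–O coupling, and the boryl group, unlike an oxygen substituent, cannot eliminate from the β-position.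

Step 9
Reactants: 15 (S)-3-(2,2-dimethylchroman-6-yl)-1-{(S)-2-(2-hydroxypropan-2-yl)-6-[(triisopropylsilyl)oxy]-2,3-dihydro-1-benzofuran-5-yl}-3-(4,4,5,5-tetramethyl-1,3,2-dioxaborolan-2-yl)propan-1-one
Product: 16 (S)-3-(2,2-dimethylchroman-6-yl)-3-hydroxy-1-{(S)-2-(2-hydroxypropan-2-yl)-6-[(triisopropylsilyl)oxy]-2,3-dihydro-1-benzofuran-5-yl}propan-1-one
Conditions: NaBO3·4H2O (4 equiv), THF/H2O 1:1, 0 °C to rt
Reagents that add atoms: sodium perborate (NaBO3, used as the tetrahydrate), [Na+].[O-]OB=O
Why: Boronate oxidation: the peroxide adds to boron and the benzylic carbon migrates from boron to oxygen with retention, so the S centre of 15 becomes the S carbinol. Perborate is only mildly basic, and the silylated phenol cannot enter a Dakin oxidation.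

Step 10
Reactants: 16 (S)-3-(2,2-dimethylchroman-6-yl)-3-hydroxy-1-{(S)-2-(2-hydroxypropan-2-yl)-6-[(triisopropylsilyl)oxy]-2,3-dihydro-1-benzofuran-5-yl}propan-1-one
Product: 17 (S)-3-(2,2-dimethylchroman-6-yl)-3-hydroxy-1-[(S)-6-hydroxy-2-(2-hydroxypropan-2-yl)-2,3-dihydro-1-benzofuran-5-yl]propan-1-one (CNP0419761.2)
Conditions: TBAF (1.2 equiv), AcOH (1.5 equiv), THF, 0 °C
Reagents that add atoms: none
Why: Fluoride cleaves the aryl silyl ether, which is activated by the ortho acyl group. The acetic acid buffer protonates the phenoxide at once, which should suppress enolisation, elimination and retro-aldol.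

## Compound list

1 | 4-bromoresorcinol | Oc1ccc(Br)c(O)c1 | starting material
2 | isoprene | C=CC(C)=C | starting material
3 | (S)-2-(prop-1-en-2-yl)-2,3-dihydro-1-benzofuran-6-ol | Oc1ccc2c(c1)O[C@H](C(C)=C)C2 | intermediate
4 | triisopropyl{[(S)-2-(prop-1-en-2-yl)-2,3-dihydro-1-benzofuran-6-yl]oxy}silane | CC(C)[Si](Oc1ccc2c(c1)O[C@H](C(C)=C)C2)(C(C)C)C(C)C | intermediate
5 | 2-{(S)-6-[(triisopropylsilyl)oxy]-2,3-dihydro-1-benzofuran-2-yl}propan-2-ol | CC(C)[Si](Oc1ccc2c(c1)O[C@H](C(C)(C)O)C2)(C(C)C)C(C)C | intermediate
6 | 2-{(S)-5-iodo-6-[(triisopropylsilyl)oxy]-2,3-dihydro-1-benzofuran-2-yl}propan-2-ol | Ic1cc2c(cc1O[Si](C(C)C)(C(C)C)C(C)C)O[C@H](C(C)(C)O)C2 | intermediate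
7 | diethyl oxalate | CCOC(=O)C(=O)OCC | starting material
8 | arylmagnesium chloride of 6 with chloromagnesium alkoxide | Cl[Mg]c1cc2c(cc1O[Si](C(C)C)(C(C)C)C(C)C)O[C@H](C(C)(C)O[Mg]Cl)C2 | intermediate (not isolated)
9 | ethyl 2-{(S)-2-(2-hydroxypropan-2-yl)-6-[(triisopropylsilyl)oxy]-2,3-dihydro-1-benzofuran-5-yl}-2-oxoacetate | CCOC(=O)C(=O)c1cc2c(cc1O[Si](C(C)C)(C(C)C)C(C)C)O[C@H](C(C)(C)O)C2 | intermediate
10 | 2-{(S)-2-(2-hydroxypropan-2-yl)-6-[(triisopropylsilyl)oxy]-2,3-dihydro-1-benzofuran-5-yl}-2-oxoacetic acid | OC(=O)C(=O)c1cc2c(cc1O[Si](C(C)C)(C(C)C)C(C)C)O[C@H](C(C)(C)O)C2 | intermediate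
11 | 4-bromophenol | Oc1ccc(Br)cc1 | starting material
12 | 6-bromo-2,2-dimethylchroman | CC1(C)CCc2cc(Br)ccc2O1 | intermediate
13 | vinylboronic acid pinacol ester | C=CB1OC(C)(C)C(C)(C)O1 | starting material
14 | potassium salt of keto acid 10 | [K+].[O-]C(=O)C(=O)c1cc2c(cc1O[Si](C(C)C)(C(C)C)C(C)C)O[C@H](C(C)(C)O)C2 | intermediate (not isolated)
15 | (S)-3-(2,2-dimethylchroman-6-yl)-1-{(S)-2-(2-hydroxypropan-2-yl)-6-[(triisopropylsilyl)oxy]-2,3-dihydro-1-benzofuran-5-yl}-3-(4,4,5,5-tetramethyl-1,3,2-dioxaborolan-2-yl)propan-1-one | CC1(C)CCc2cc([C@@H](B3OC(C)(C)C(C)(C)O3)CC(=O)c4cc5c(cc4O[Si](C(C)C)(C(C)C)C(C)C)O[C@H](C(C)(C)O)C5)ccc2O1 | intermediate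
16 | (S)-3-(2,2-dimethylchroman-6-yl)-3-hydroxy-1-{(S)-2-(2-hydroxypropan-2-yl)-6-[(triisopropylsilyl)oxy]-2,3-dihydro-1-benzofuran-5-yl}propan-1-one | CC1(C)CCc2cc([C@@H](O)CC(=O)c3cc4c(cc3O[Si](C(C)C)(C(C)C)C(C)C)O[C@H](C(C)(C)O)C4)ccc2O1 | intermediate
17 | (S)-3-(2,2-dimethylchroman-6-yl)-3-hydroxy-1-[(S)-6-hydroxy-2-(2-hydroxypropan-2-yl)-2,3-dihydro-1-benzofuran-5-yl]propan-1-one | CC1(C)CCc2cc([C@@H](O)CC(=O)c3cc4c(cc3O)O[C@H](C(C)(C)O)C4)ccc2O1 | target

## Step count and least certain steps

Total: 10 steps. Longest linear sequence: 9 steps (steps 1 to 6, then 8, 9 and 10); step 7 is the one-step branch to 12.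

**Step 8 (key step, proposed new method).**
- **What may go wrong:** the aroyl radical may be captured by aryl-nickel before it adds to 13, which is direct acyl–aryl coupling. The α-boryl radical may be reduced or may add to further 13 before nickel captures it. Facial discrimination at nickel may be incomplete, giving a diastereomer mixture that is hard to separate.
- **Fallback (known chemistry), from 12 and 6, returning at 15:** Heck reaction of 12 with N-methoxy-N-methylacrylamide (Pd(OAc)2, P(o-tol)3, Et3N, DMF, 100 °C) gives (E)-3-(2,2-dimethylchroman-6-yl)-N-methoxy-N-methylprop-2-enamide F1. The Grignard reagent 8, made from 6 as in step 5, adds to F1 to give the enone (E)-3-(2,2-dimethylchroman-6-yl)-1-{(S)-2-(2-hydroxypropan-2-yl)-6-[(triisopropylsilyl)oxy]-2,3-dihydro-1-benzofuran-5-yl}prop-2-en-1-one F2. Copper-catalysed asymmetric conjugate borylation of F2 (CuCl, NaOt-Bu, chiral bisphosphine such as QuinoxP*, B2pin2, MeOH, THF, rt) puts boron on the β-carbon and gives 15.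

**Step 1.**
- **What may go wrong:** oxidative addition into the C–Br bond may be slow because the doubly deprotonated resorcinol is very electron-rich. The higher temperature then needed may erode enantioselectivity.
- **Fallback, from 1, returning at 5:** double silylation (TIPSCl, imidazole) gives 4-bromo-1,3-bis[(triisopropylsilyl)oxy]benzene F3. Bromine–lithium exchange (t-BuLi, THF, −78 °C) and alkylation with prenyl bromide in the presence of CuBr·SMe2 give 1-(3-methylbut-2-en-1-yl)-2,4-bis[(triisopropylsilyl)oxy]benzene F4. Shi epoxidation (fructose-derived ketone of the required antipode, KHSO5 as 2KHSO5·KHSO4·K2SO4, buffered MeCN/H2O) gives (R)-3-{2,4-bis[(triisopropylsilyl)oxy]benzyl}-2,2-dimethyloxirane F5. TBAF frees both phenols, and the ortho phenoxide opens the epoxide 5-exo at the secondary carbon with inversion to give (S)-2-(2-hydroxypropan-2-yl)-2,3-dihydro-1-benzofuran-6-ol F6. Selective silylation of the phenol (TIPSCl, imidazole) gives 5.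

**Step 6.**
- **What may go wrong:** hydroxide may attack silicon in competition with ester hydrolysis, because the ortho acyl group makes the phenoxide a good leaving group. The phenol protection would then be lost before the key step.
- **Fallback, from 6, returning at 10:** the Grignard reagent 8, made as in step 5, is added to diallyl oxalate in place of 7 to give allyl 2-{(S)-2-(2-hydroxypropan-2-yl)-6-[(triisopropylsilyl)oxy]-2,3-dihydro-1-benzofuran-5-yl}-2-oxoacetate F7. The allyl ester is cleaved without base by Pd(PPh3)4 (5 mol%) and PhSiH3 in CH2Cl2 at rt, and aqueous work-up gives 10.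

**Step 10.**
- **What may go wrong:** the basicity of fluoride or of the liberated phenoxide may trigger enolisation and β-elimination of the benzylic hydroxyl, followed by conjugate ring closure, or retro-aldol cleavage. The perborate step before it carries a related risk of silyl loss followed by Dakin cleavage.
- **Fallback, from 15, returning at 17:** the order of the last two operations is reversed. Buffered fluoride (TBAF, AcOH, THF, 0 °C) on 15 gives the phenol boronate (S)-3-(2,2-dimethylchroman-6-yl)-1-[(S)-6-hydroxy-2-(2-hydroxypropan-2-yl)-2,3-dihydro-1-benzofuran-5-yl]-3-(4,4,5,5-tetramethyl-1,3,2-dioxaborolan-2-yl)propan-1-one F8, in which the β-substituent is boron and cannot leave. The C–B bond is then oxidised with trimethylamine N-oxide (THF, 50 °C, aqueous work-up), a neutral oxidant that is not a peroxide and so cannot effect Dakin cleavage, to give 17.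

## Further compounds

F1 | step 8 | (E)-3-(2,2-dimethylchroman-6-yl)-N-methoxy-N-methylprop-2-enamide | CON(C)C(=O)/C=C/c1ccc2OC(C)(C)CCc2c1
F2 | step 8 | (E)-3-(2,2-dimethylchroman-6-yl)-1-{(S)-2-(2-hydroxypropan-2-yl)-6-[(triisopropylsilyl)oxy]-2,3-dihydro-1-benzofuran-5-yl}prop-2-en-1-one | CC1(C)CCc2cc(/C=C/C(=O)c3cc4c(cc3O[Si](C(C)C)(C(C)C)C(C)C)O[C@H](C(C)(C)O)C4)ccc2O1
F3 | step 1 | 4-bromo-1,3-bis[(triisopropylsilyl)oxy]benzene | CC(C)[Si](Oc1ccc(Br)c(O[Si](C(C)C)(C(C)C)C(C)C)c1)(C(C)C)C(C)C
F4 | step 1 | 1-(3-methylbut-2-en-1-yl)-2,4-bis[(triisopropylsilyl)oxy]benzene | CC(C)=CCc1ccc(O[Si](C(C)C)(C(C)C)C(C)C)cc1O[Si](C(C)C)(C(C)C)C(C)C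
F5 | step 1 | (R)-3-{2,4-bis[(triisopropylsilyl)oxy]benzyl}-2,2-dimethyloxirane | CC1(C)O[C@@H]1Cc1ccc(O[Si](C(C)C)(C(C)C)C(C)C)cc1O[Si](C(C)C)(C(C)C)C(C)C
F6 | step 1 | (S)-2-(2-hydroxypropan-2-yl)-2,3-dihydro-1-benzofuran-6-ol | Oc1ccc2c(c1)O[C@H](C(C)(C)O)C2
F7 | step 6 | allyl 2-{(S)-2-(2-hydroxypropan-2-yl)-6-[(triisopropylsilyl)oxy]-2,3-dihydro-1-benzofuran-5-yl}-2-oxoacetate | C=CCOC(=O)C(=O)c1cc2c(cc1O[Si](C(C)C)(C(C)C)C(C)C)O[C@H](C(C)(C)O)C2
F8 | step 10 | (S)-3-(2,2-dimethylchroman-6-yl)-1-[(S)-6-hydroxy-2-(2-hydroxypropan-2-yl)-2,3-dihydro-1-benzofuran-5-yl]-3-(4,4,5,5-tetramethyl-1,3,2-dioxaborolan-2-yl)propan-1-one | CC1(C)CCc2cc([C@@H](B3OC(C)(C)C(C)(C)O3)CC(=O)c4cc5c(cc4O)O[C@H](C(C)(C)O)C5)ccc2O1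
A1 | alternative 1 | L-tyrosine | N[C@@H](Cc1ccc(O)cc1)C(=O)O
A2 | alternative 1 | (S)-1-[4-(benzyloxy)phenyl]-3-methylbutane-2,3-diol | O[C@H](C(C)(C)O)Cc1ccc(OCc2ccccc2)cc1
A3 | alternative 1 | (S)-6-benzyloxy-2-(2-hydroxypropan-2-yl)-2,3-dihydrobenzofuran | c1ccccc1COc1ccc2c(c1)O[C@H](C(C)(C)O)C2
A4 | alternative 2 | (S)-5-[2,2-bis(trimethylsilyloxy)ethenyl]-2-[2-(triethylsilyloxy)propan-2-yl]-2,3-dihydrofuran | C[Si](C)(C)OC(O[Si](C)(C)C)=CC1=CC[C@@H](C(C)(C)O[Si](CC)(CC)CC)O1
A5 | alternative 2 | (S)-5-(tert-butyldimethylsilyloxy)-5-(2,2-dimethylchroman-6-yl)pent-1-yn-3-one | C#CC(=O)C[C@H](O[Si](C)(C)C(C)(C)C)c1ccc2OC(C)(C)CCc2c1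
A6 | alternative 2 | bis-silyl ether of the target (carbinol tert-butyldimethylsilyl ether, tertiary triethylsilyl ether) | CC1(C)CCc2cc([C@@H](O[Si](C)(C)C(C)(C)C)CC(=O)c3cc4c(cc3O)O[C@H](C(C)(C)O[Si](CC)(CC)CC)C4)ccc2O1
A7 | alternative 3 | (S)-1-(5-bromo-2,4-dihydroxyphenyl)-3-(tert-butyldimethylsilyloxy)-3-(2,2-dimethylchroman-6-yl)propan-1-one | CC1(C)CCc2cc([C@@H](O[Si](C)(C)C(C)(C)C)CC(=O)c3cc(Br)c(O)cc3O)ccc2O1
A8 | alternative 3 | (S)-3-(tert-butyldimethylsilyloxy)-3-(2,2-dimethylchroman-6-yl)-1-[(S)-6-hydroxy-2-(prop-1-en-2-yl)-2,3-dihydrobenzofuran-5-yl]propan-1-one | CC1(C)CCc2cc([C@@H](O[Si](C)(C)C(C)(C)C)CC(=O)c3cc4c(cc3O)O[C@H](C(C)=C)C4)ccc2O1
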